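**Plan**

- Labels: C-a is the CH that bears the 2-hydroxy-2-methylpropyl chain; C-b and C-c are the two ring-fusion CH groups. Ring P is the pyran of quinolinone A (O-P, C-c, C-b, C-a, C-3A, C-4A). Ring Q is the dimethylpyran of quinolinone B (O-Q, CMe2, C-b, C-c, C-3B, C-4B).
- Enabling feature: ring Q is a 3,4-dihydro-2H-pyran on the enol unit C-3B=C-4B–O-Q of a 4-hydroxyquinolin-2-one, and C-c, which it shares with ring P, is a methine bonded to O-P, C-3B and C-b. This is the retron of a hetero-Diels–Alder reaction between the oxadiene O-Q=C-4B–C-3B=C-c and the alkene C-b=CMe2, with C-c at the orthoformate level and both halves the same quinolinone.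
- Cuts: C-c–C-b and O-Q–CMe2 (cycloaddition); C-c–O-P and C-c–C-3B (C-c becomes HC(OMe)3); the two carbinol methyl groups (MeMgBr); C-3A–C-a (Michael addition to a commercial dienone); the quinolinone ring (N-methylaniline plus malonate).
- Forward: quinolinone, Michael adduct, tertiary alcohol, silyl ether; then a second equivalent of the quinolinone, the orthoformate and this alkenyl enol are joined in one flask, where rings P and Q close in a single cycloaddition and ring Q is completed last; desilylation ends the route.
- Stereochemistry: C-a comes from a diamine-catalysed asymmetric Michael addition; C-b comes from C-a by allylic strain, and C-c from the endo mode of the cycloaddition.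

Key step: step 6

Assumption: compound 8 is drawn in its open keto form although it equilibrates with cyclic hemiketals. The facial sense of step 3 is taken over from the analogous warfarin-forming Michael addition and would be confirmed before proceeding.

**Step 1**
Reactants: 1 2,3-dimethoxyaniline
Product: 3 2,3-dimethoxy-N-methylaniline, via N-(methoxymethyl)-2,3-dimethoxyaniline 2 (not isolated)
Conditions: (CH2O)n, NaOMe, MeOH, reflux; then NaBH4, reflux
Reagents that add atoms: formaldehyde (as paraformaldehyde), C=O
Why: Condensation with formaldehyde in NaOMe/MeOH stops at the N-(methoxymethyl)amine, which NaBH4 reduces to the N-methylaniline (reductive amination), a sequence that avoids dimethylation.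

**Step 2**
Reactants: 3 2,3-dimethoxy-N-methylaniline; 4 diethyl malonate
Product: 6 4-hydroxy-7,8-dimethoxy-1-methylquinolin-2(1H)-one, via malonamate ester 5 (not isolated)
Conditions: Ph2O, 250 °C, EtOH distilled off
Reagents that add atoms: none
Why: Thermal aminolysis gives the malonanilide ester, which should cyclise by intramolecular Friedel–Crafts-type acylation (through the acyl ketene) at the only free ortho position, para to the 3-methoxy group, so only the 7,8-dimethoxy isomer can form.

**Step 3**
Reactants: 6 4-hydroxy-7,8-dimethoxy-1-methylquinolin-2(1H)-one; 7 (3E)-6-methylhepta-3,5-dien-2-one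
Product: 8 4-hydroxy-7,8-dimethoxy-1-methyl-3-[(4S)-2-methyl-6-oxohept-2-en-4-yl]quinolin-2(1H)-one
Conditions: (S,S)-1,2-diphenylethane-1,2-diamine (10 mol %), AcOH (10 equiv), THF, rt
Reagents that add atoms: none
Why: Iminium activation of the dienone by the primary diamine and 1,4-addition of the vinylogous acid through C-3 (the asymmetric Michael reaction used for warfarin) should create C-a as S, 1,6-addition being blocked by the fully substituted terminus and the face being that used when the (S,S)-diamine gives (S)-warfarin.

**Step 4**
Reactants: 8 Michael adduct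
Product: 9 4-hydroxy-3-[(4S)-6-hydroxy-2,6-dimethylhept-2-en-4-yl]-7,8-dimethoxy-1-methylquinolin-2(1H)-one
Conditions: MeMgBr (5 equiv), THF, −20 °C to rt; aq NH4Cl
Reagents that add atoms: methylmagnesium bromide, C[Mg]Br
Why: Grignard addition, in which the first equivalent deprotonates the 4-OH and so opens the hemiketal, leaving the methyl ketone as the only electrophilic carbonyl (the vinylogous carbamate C-2 carbonyl is inert) and C-a untouched.

**Step 5**
Reactants: 9 diol
Product: 11 4-hydroxy-3-[(4S)-2,6-dimethyl-6-(triethylsilyloxy)hept-2-en-4-yl]-7,8-dimethoxy-1-methylquinolin-2(1H)-one, via bis(triethylsilyl) ether 10 (not isolated)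
Conditions: Et3SiOTf (2.5 equiv), 2,6-lutidine, CH2Cl2, −78 to 0 °C; then K2CO3 (cat.), MeOH, 0 °C
Reagents that add atoms: triethylsilyl trifluoromethanesulfonate, CC[Si](CC)(CC)OS(=O)(=O)C(F)(F)F
Why: Silylation of both hydroxyl groups followed by mild methanolysis, which removes only the labile enol silyl group, masks the tertiary alcohol so that it cannot enter the alkoxy exchange of step 6.

**Step 6**
Reactants: 11 silyl-protected alkenyl enol; 6 4-hydroxy-7,8-dimethoxy-1-methylquinolin-2(1H)-one; 12 trimethyl orthoformate
Product: 15 O-triethylsilyl ether of the target (cis-fused; C-a S / C-b S / C-c R), via methoxymethylidene dione 13 (not isolated), via aryloxymethylidene dione 14 (not isolated)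
Conditions: (a) 6 (1.5 equiv), HC(OMe)3 (neat), 100 °C, then evaporation; (b) 11, PhMe, 5 Å molecular sieves, 110 °C
Reagents that add atoms: none
Why: Proposed new method: 6 should condense through C-3 with the orthoformate to the 3-(methoxymethylidene)-2,4-dione 13; the enolic 4-OH of 11 then exchanges the methoxy group by addition–elimination at that carbon (the sieves take up the methanol) to give 14, whose oxadiene O-Q=C-4B–C-3B=C-c is trapped irreversibly by the tethered alkene C-b=CMe2 in an intramolecular hetero-Diels–Alder reaction with inverse electron demand, which drains the unfavourable exchange equilibrium. The closest known reaction types are the domino Knoevenagel/hetero-Diels–Alder reaction of cyclic 1,3-dicarbonyl compounds with alkenyl aldehydes and the orthoformate-mediated intramolecular cycloaddition of alkoxy-substituted ortho-quinone methides formed from salicylaldehydes and unsaturated alcohols; new are the orthoformate carbon as the third component and an enolic oxygen as the first tether atom. Ring P closes as the six-membered tether ring when C-c bonds to C-b, and ring Q is the [4+2] ring itself, completed by the O-Q–CMe2 bond, the later of the two bonds in an asynchronous transition state because positive charge builds up on the tertiary carbon. C-b is set by C-a through allylic 1,3-strain: H-a lies in the alkene plane next to the cis methyl group, the quinolinone that carries the tether and the silyloxyalkyl chain occupy opposite faces, and the diene can only reach the face of its own tether, so H-a and H-b end up trans. C-c follows from the endo (syn) transition state expected for a tether that contains the planar C-3A=C-4A–O-P unit, which gives the cis ring fusion (H-b and H-c cis). The step needs the ketone carbonyl C-4B=O and not the lactam carbonyl as diene terminus (the ketone is the more electron-poor and its use gives the aromatic 2-quinolone), O-attack of 11 (its C-3 is blocked), and no methine-bridged bis-quinolinone (6 is consumed in stage a before 11 is added).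

**Step 7**
Reactants: 15 O-triethylsilyl ether of the target
Product: 16 target
Conditions: HF·pyridine, pyridine, THF, 0 °C to rt
Reagents that add atoms: none
Why: Fluoride-mediated desilylation of the tertiary silyl ether under buffered conditions should leave the acid-labile tertiary aryl ether of ring Q and the C-c–O-P bond intact and touches no stereocentre.

**Compound list**

1 | 2,3-dimethoxyaniline | COc1cccc(N)c1OC | starting material
2 | N-(methoxymethyl)-2,3-dimethoxyaniline | COCNc1cccc(OC)c1OC | intermediate
3 | 2,3-dimethoxy-N-methylaniline | CNc1cccc(OC)c1OC | intermediate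
4 | diethyl malonate | CCOC(=O)CC(=O)OCC | starting material
5 | ethyl 3-[(2,3-dimethoxyphenyl)(methyl)amino]-3-oxopropanoate | CCOC(=O)CC(=O)N(C)c1cccc(OC)c1OC | intermediate
6 | 4-hydroxy-7,8-dimethoxy-1-methylquinolin-2(1H)-one | COc1ccc2c(O)cc(=O)n(C)c2c1OC | intermediate
7 | (3E)-6-methylhepta-3,5-dien-2-one | CC(=O)/C=C/C=C(C)C | starting material
8 | 4-hydroxy-7,8-dimethoxy-1-methyl-3-[(4S)-2-methyl-6-oxohept-2-en-4-yl]quinolin-2(1H)-one | COc1ccc2c(O)c(c(=O)n(C)c2c1OC)[C@@H](CC(C)=O)C=C(C)C | intermediate
9 | 4-hydroxy-3-[(4S)-6-hydroxy-2,6-dimethylhept-2-en-4-yl]-7,8-dimethoxy-1-methylquinolin-2(1H)-one | COc1ccc2c(O)c(c(=O)n(C)c2c1OC)[C@@H](CC(C)(C)O)C=C(C)C | intermediate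
10 | 3-[(4S)-2,6-dimethyl-6-(triethylsilyloxy)hept-2-en-4-yl]-7,8-dimethoxy-1-methyl-4-(triethylsilyloxy)quinolin-2(1H)-one | COc1ccc2c(O[Si](CC)(CC)CC)c(c(=O)n(C)c2c1OC)[C@@H](CC(C)(C)O[Si](CC)(CC)CC)C=C(C)C | intermediate
11 | 4-hydroxy-3-[(4S)-2,6-dimethyl-6-(triethylsilyloxy)hept-2-en-4-yl]-7,8-dimethoxy-1-methylquinolin-2(1H)-one | COc1ccc2c(O)c(c(=O)n(C)c2c1OC)[C@@H](CC(C)(C)O[Si](CC)(CC)CC)C=C(C)C | intermediate
12 | trimethyl orthoformate | COC(OC)OC | starting material
13 | 7,8-dimethoxy-3-(methoxymethylidene)-1-methylquinoline-2,4(1H,3H)-dione (E/Z mixture) | COC=C1C(=O)c2ccc(OC)c(OC)c2N(C)C1=O | intermediate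
14 | 3-(aryloxymethylidene)-7,8-dimethoxy-1-methylquinoline-2,4(1H,3H)-dione, in which the aryloxy group is the 4-oxy residue of 11 | COc1ccc2c(OC=C3C(=O)c4ccc(OC)c(OC)c4N(C)C3=O)c(c(=O)n(C)c2c1OC)[C@@H](CC(C)(C)O[Si](CC)(CC)CC)C=C(C)C | intermediate
15 | O-triethylsilyl ether of 16 (silyl group on the tertiary alcohol; C-a S, C-b S, C-c R) | COc1ccc2c3c(c(=O)n(C)c2c1OC)[C@@H](CC(C)(C)O[Si](CC)(CC)CC)[C@H]1[C@@H](O3)c2c(c3ccc(OC)c(OC)c3n(C)c2=O)OC1(C)C | intermediate
16 | target: 7,8-dimethoxy-6-methyl-3,4-dihydro-2H-pyrano[3,2-c]quinolin-5(6H)-one (unit A) with a 2-hydroxy-2-methylpropyl group at C-4 (C-a, S), whose C-3 (C-b, S) and C-2 (C-c, R) are at the same time C-3 and C-4 of a second 7,8-dimethoxy-2,2,6-trimethyl-3,4-dihydro-2H-pyrano[3,2-c]quinolin-5(6H)-one (unit B); cis ring fusion, H-a trans to H-b | COc1ccc2c3c(c(=O)n(C)c2c1OC)[C@@H](CC(C)(C)O)[C@H]1[C@@H](O3)c2c(c3ccc(OC)c(OC)c3n(C)c2=O)OC1(C)C | target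

**Step count and risks**

Total step count: 7. Longest linear sequence: 7 steps (1 to 16); the second equivalent of 6 and the orthoformate 12 enter in step 6.

Steps most likely to fail:

1. Step 6 (proposed new method). The methoxy/aryloxy exchange may not turn over, because the anhydride-like diene 14 can revert to 13 faster than it cyclises. The cycloaddition may also give poor cis/trans selectivity at the ring fusion, or use the lactam carbonyl. The fallback uses known reaction types and sets out from 11. A Me2AlCl-promoted carbonyl-ene reaction with paraformaldehyde would add the missing carbon to C-b and turn the alkene into an isopropenyl group, giving 4-hydroxy-3-[(3R,4S)-3-(hydroxymethyl)-2,6-dimethyl-6-(triethylsilyloxy)hept-1-en-4-yl]-7,8-dimethoxy-1-methylquinolin-2(1H)-one F1. Parikh–Doering oxidation (SO3·pyridine, DMSO, Et3N) would give the aldehyde, which closes on the 4-OH to the lactol (3R,4S)-2-hydroxy-7,8-dimethoxy-6-methyl-4-[2-methyl-2-(triethylsilyloxy)propyl]-3-(prop-1-en-2-yl)-3,4-dihydro-2H-pyrano[3,2-c]quinolin-5(6H)-one F2. This already holds ring P, and its C-b is epimerisable next to the masked aldehyde and should settle trans to the C-a chain. TsOH in CH2Cl2 with 6 would then alkylate C-3 of 6 with the lactol-derived oxocarbenium ion (Friedel–Crafts type) and add the 4-OH of that unit to the isopropenyl group (the closure known from ortho-alkenylphenols to dimethylchromans), so that ring Q again closes last. C-c can equilibrate under the acid through reversible ionisation of the C-c–O-P bond, and the cis fusion is expected to be favoured because only it lets O-P turn away from the lactam carbonyl of unit B. The silyl ether should be lost under the acid, so the fallback comes back to the route at 16.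

2. Step 3. Face selectivity may be insufficient or reversed with an alkenyl instead of an aryl substituent on the enone, and 1,6-addition may compete. The fallback sets out from 6 and replaces the enone by an enal under secondary-amine catalysis, whose facial model is well established. (2E)-5-Methylhexa-2,4-dienal F3 would be made by Wittig reaction of 3-methylbut-2-enal with (triphenylphosphoranylidene)acetaldehyde. Iminium catalysis by (S)-2-[diphenyl(trimethylsilyloxy)methyl]pyrrolidine with PhCO2H would give, by Michael addition and hemiacetalisation, (4S)-2-hydroxy-7,8-dimethoxy-6-methyl-4-(2-methylprop-1-en-1-yl)-3,4-dihydro-2H-pyrano[3,2-c]quinolin-5(6H)-one F4. Oxidation with TEMPO (cat.) and PhI(OAc)2 would give (4S)-7,8-dimethoxy-6-methyl-4-(2-methylprop-1-en-1-yl)-3,4-dihydro-2H-pyrano[3,2-c]quinoline-2,5(6H)-dione F5, and MeMgBr would open this lactone to the tertiary alcohol. The fallback comes back to the route at 9.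

3. Step 2. At 250 °C the product may condense with a second malonate to a pyrano-fused by-product, and methyl ethers may be cleaved. The fallback sets out from 3 and separates acylation from ring closure. Heating 3 with 2,2-dimethyl-1,3-dioxane-4,6-dione in toluene at 100 °C would give 3-[(2,3-dimethoxyphenyl)(methyl)amino]-3-oxopropanoic acid F6, and P2O5 in MeSO3H at 70 °C would cyclise it by Friedel–Crafts acylation. The fallback comes back to the route at 6.

**Further compounds**

F1 | step 6 | 4-hydroxy-3-[(3R,4S)-3-(hydroxymethyl)-2,6-dimethyl-6-(triethylsilyloxy)hept-1-en-4-yl]-7,8-dimethoxy-1-methylquinolin-2(1H)-one | COc1ccc2c(O)c(c(=O)n(C)c2c1OC)[C@@H](CC(C)(C)O[Si](CC)(CC)CC)[C@H](C(C)=C)CO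
F2 | step 6 | (3R,4S)-2-hydroxy-7,8-dimethoxy-6-methyl-4-[2-methyl-2-(triethylsilyloxy)propyl]-3-(prop-1-en-2-yl)-3,4-dihydro-2H-pyrano[3,2-c]quinolin-5(6H)-one (anomer mixture) | COc1ccc2c3c(c(=O)n(C)c2c1OC)[C@@H](CC(C)(C)O[Si](CC)(CC)CC)[C@H](C(C)=C)C(O)O3
F3 | step 3 | (2E)-5-methylhexa-2,4-dienal | CC(C)=C/C=C/C=O
F4 | step 3 | (4S)-2-hydroxy-7,8-dimethoxy-6-methyl-4-(2-methylprop-1-en-1-yl)-3,4-dihydro-2H-pyrano[3,2-c]quinolin-5(6H)-one (anomer mixture) | COc1ccc2c3c(c(=O)n(C)c2c1OC)[C@H](C=C(C)C)CC(O)O3
F5 | step 3 | (4S)-7,8-dimethoxy-6-methyl-4-(2-methylprop-1-en-1-yl)-3,4-dihydro-2H-pyrano[3,2-c]quinoline-2,5(6H)-dione | COc1ccc2c3c(c(=O)n(C)c2c1OC)[C@H](C=C(C)C)CC(=O)O3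
F6 | step 2 | 3-[(2,3-dimethoxyphenyl)(methyl)amino]-3-oxopropanoic acid | OC(=O)CC(=O)N(C)c1cccc(OC)c1OC
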